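Assumption: the protected commercial reagents 2, 9 and 24 are bought as such (their cores are propargyl alcohol, acetylene and butane-1,2,4-triol). Atom labels C1–C15 are those of the germacrane skeleton of the target. TBS = tert-butyldimethylsilyl, TBDPS = tert-butyldiphenylsilyl, TIPS = triisopropylsilyl, Ts = 4-methylphenylsulfonyl. Racemate 12 is written as both enantiomers.

**Retrosynthetic overview**
1. Target 31 ⇐ singlet-oxygen ene reaction of the 1(10)E-olefin 30 (gives C1–OOH and the 10(14)-methylene) ⇐ acetonide 29.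
2. cis-Fused α-methylene lactone 29 ⇐ cyclocarbonylation of the 6-hydroxy-7-ethynyl compound 28 ⇐ Evans–Tishchenko coupling of β-hydroxy ketone 23 with enal 27 (sets C6, puts the ester on O8).
3. Ten-membered dienone 21 ⇐ key ring expansion of cyclopentanone 18: iodine–lithium exchange, alkenyllithium closure of a seven-membered ring onto the ketone, Grob fragmentation of the C6–C10 bond (five → ten).
4. 18 ⇐ cyclopentenone 14 + iodo aldehyde 7 (Morita–Baylis–Hillman, then chelate-controlled reductive methylation); 14 ⇐ furfural by Piancatelli rearrangement and lipase resolution.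
5. Ring order: furan → cyclopentenone → transient cyclopentane-fused cycloheptene → cyclodecadienone → γ-lactone.

**Route**

Step 1
Reactants: 1 2-(2-bromoethyl)-1,3-dioxolane; 2 tert-butyl(diphenyl)(prop-2-yn-1-yloxy)silane
Product: 6 2-[(3E)-3-(TBDPSO-methyl)-4-iodobut-3-en-1-yl]-1,3-dioxolane, via Grignard reagent 3 (not isolated), via alkylcopper 4 (not isolated), via alkenylcopper 5 (not isolated)
Conditions: 1, Mg, THF, 25 °C; CuBr·SMe2, Et2O/Me2S, −45 °C; 2, −25 °C; I2, −78 → 0 °C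
Reagents that add atoms: iodine, II
Why: Normant carbocupration adds the alkylcopper syn across the terminal alkyne with the alkyl group on the internal carbon, and iodinolysis with retention gives the iodoalkene with I cis to the new chain, the geometry that later becomes the ring-cis C4=C5 bond.

Step 2
Reactants: 6 2-[(3E)-3-(TBDPSO-methyl)-4-iodobut-3-en-1-yl]-1,3-dioxolane
Product: 7 (4E)-4-(TBDPSO-methyl)-5-iodopent-4-enal
Conditions: AcOH/H2O (4:1), 50 °C
Reagents that add atoms: water, O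
Why: Acid-catalysed acetal hydrolysis; the TBDPS ether and the iodoalkene are stable to aqueous acetic acid.

Step 3
Reactants: 8 furan-2-carbaldehyde; 9 ethynyltri(propan-2-yl)silane
Product: 11 rac-1-(furan-2-yl)-3-(TIPS)prop-2-yn-1-ol, via lithium acetylide 10 (not isolated)
Conditions: 9, n-BuLi, THF, −78 °C; 8, −78 → 0 °C; H2O
Reagents that add atoms: none
Why: 1,2-Addition of a lithium acetylide to an aldehyde; the carbinol centre is lost in the next step, so the racemate is used.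

Step 4
Reactants: 11 rac-1-(furan-2-yl)-3-(TIPS)prop-2-yn-1-ol
Product: 12 rac-trans-4-hydroxy-5-(TIPS-ethynyl)cyclopent-2-en-1-one
Conditions: Dy(OTf)3 (10 mol %), t-BuOH/H2O (5:1), 80 °C
Reagents that add atoms: water, O
Why: Piancatelli rearrangement (furfuryl cation, water addition, ring opening, conrotatory 4π closure) gives only the trans-4-hydroxy-5-substituted cyclopentenone, i.e. the C8–O/C7–C11 trans relationship, as a racemate.

Step 5
Reactants: 12 rac-trans-4-hydroxy-5-(TIPS-ethynyl)cyclopent-2-en-1-one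
Product: 13 (4S,5R)-4-hydroxy-5-(TIPS-ethynyl)cyclopent-2-en-1-one
Conditions: lipase from Burkholderia cepacia (immobilised), vinyl acetate, MTBE, 30 °C, stopped at about 52 % conversion
Reagents that add atoms: none
Why: Lipase-catalysed acylative kinetic resolution: with the alkynyl-bearing C5 as the large group (Kazlauskas rule) the (4R)-alcohol is acetylated and the wanted (4S,5R)-alcohol is recovered, which fixes the absolute configuration of C7 and C8.

Step 6
Reactants: 13 (4S,5R)-4-hydroxy-5-(TIPS-ethynyl)cyclopent-2-en-1-one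
Product: 14 (4S,5R)-4-(TBSO)-5-(TIPS-ethynyl)cyclopent-2-en-1-one
Conditions: TBSCl, imidazole, DMF, 0 → 25 °C
Reagents that add atoms: tert-butyl(chloro)dimethylsilane, C[Si](C)(Cl)C(C)(C)C
Why: Standard silylation protects O8 under conditions too mild to epimerise C7.

Step 7
Reactants: 14 (4S,5R)-4-(TBSO)-5-(TIPS-ethynyl)cyclopent-2-en-1-one; 7 (4E)-4-(TBDPSO-methyl)-5-iodopent-4-enal
Product: 15 (4S,5R)-2-[(1R,4E)-4-(TBDPSO-methyl)-1-hydroxy-5-iodopent-4-en-1-yl]-4-(TBSO)-5-(TIPS-ethynyl)cyclopent-2-en-1-one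
Conditions: PBu3 (0.2 equiv), phenol (0.2 equiv), THF, 25 °C; carbinol epimers separated
Reagents that add atoms: none
Why: Morita–Baylis–Hillman reaction of the enone α-carbon (C10) with aldehyde 7 forms the C10–C1 bond; both carbinol epimers form and are separated, and the (1R)-epimer, matched for step 8, is carried on.

Step 8
Reactants: 15 (4S,5R)-2-[(1R,4E)-4-(TBDPSO-methyl)-1-hydroxy-5-iodopent-4-en-1-yl]-4-(TBSO)-5-(TIPS-ethynyl)cyclopent-2-en-1-one
Product: 17 (2S,4S,5R)-2-[(1R,4E)-4-(TBDPSO-methyl)-1-hydroxy-5-iodopent-4-en-1-yl]-4-(TBSO)-2-methyl-5-(TIPS-ethynyl)cyclopentan-1-one, via dilithium enolate alkoxide 16 (not isolated)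
Conditions: LiBH(s-Bu)3 (2.2 equiv), THF, −78 °C; MeI (5 equiv), −78 → −30 °C; H2O
Reagents that add atoms: iodomethane, CI
Why: Conjugate reduction gives the regiodefined lithium enolate chelated to the C1 alkoxide, and Fráter–Seebach-type methylation anti to the carbinol substituent (and anti to OTBS) sets the quaternary C10 with OH and CH3 anti, the relationship that later dictates the E geometry of the 1(10)-olefin.

Step 9
Reactants: 17 (2S,4S,5R)-2-[(1R,4E)-4-(TBDPSO-methyl)-1-hydroxy-5-iodopent-4-en-1-yl]-4-(TBSO)-2-methyl-5-(TIPS-ethynyl)cyclopentan-1-one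
Product: 18 side-chain C1 tosylate of 17
Conditions: TsCl, Et3N, Me3N·HCl (cat.), CH2Cl2, 0 → 25 °C
Reagents that add atoms: 4-methylbenzenesulfonyl chloride, Cc1ccc(cc1)S(Cl)(=O)=O
Why: Amine-catalysed sulfonylation of the hindered secondary alcohol; a tosylate is used because it has no acidic α-hydrogens for the organolithium of step 10, and the quaternary C10 prevents β-elimination.

Step 10
Reactants: 18 side-chain C1 tosylate of 17
Product: 21 (2E,6E,9S,10R)-3-(TBDPSO-methyl)-9-(TBSO)-7-methyl-10-(TIPS-ethynyl)cyclodeca-2,6-dien-1-one, via alkenyllithium 19 (not isolated), via bicyclic lithium alkoxide 20 (not isolated)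
Conditions: t-BuLi (2.05 equiv), THF/Et2O/pentane (4:1:1), −100 °C; −78 °C, 1 h; then 0 °C, 2 h; pH 7 buffer
Reagents that add atoms: none
Why: Proposed new method: iodine–lithium exchange is faster than attack of t-BuLi on the hindered ketone and gives alkenyllithium 19 with retention; its intramolecular 1,2-addition closes the seven-membered ring to the cis-fused lithium alkoxide 20, in which O, CH3 and OTs are cis so that the C6–C10 bond is antiperiplanar to the equatorial C1–OTs bond (no oxetane possible), and warming triggers Grob fragmentation that opens the cyclopentane into the ten-membered ring, the C1/C10 relative configuration giving the 1(10)E olefin stereospecifically while the ring-cis C4=C5 bond comes from the iodoalkene; the closest known reactions are the SmI2-mediated Barbier cyclisation/Grob fragmentation of iodoalkyl β-mesyloxy ketones (alkyl iodides only), halogen–lithium exchange cyclisations of alkenyl iodides onto ketones and the addition/Grob fragmentation of β-sulfonyloxy ketones with external nucleophiles, none of which has been run as an alkenyl-anion ring-expansion cascade.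

Step 11
Reactants: 21 (2E,6E,9S,10R)-3-(TBDPSO-methyl)-9-(TBSO)-7-methyl-10-(TIPS-ethynyl)cyclodeca-2,6-dien-1-one
Product: 22 (2E,6E,9S,10R)-10-ethynyl-9-hydroxy-3-(hydroxymethyl)-7-methylcyclodeca-2,6-dien-1-one
Conditions: Bu4NF (5 equiv), AcOH (5 equiv), THF, 0 → 25 °C
Reagents that add atoms: none
Why: Acetic acid-buffered fluoride cleaves the two O-silyl groups and the alkynyl C–Si bond while avoiding retro-aldol cleavage or elimination of the β-hydroxy ketone.

Step 12
Reactants: 22 (2E,6E,9S,10R)-10-ethynyl-9-hydroxy-3-(hydroxymethyl)-7-methylcyclodeca-2,6-dien-1-one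
Product: 23 (2E,6E,9S,10R)-3-(acetoxymethyl)-10-ethynyl-9-hydroxy-7-methylcyclodeca-2,6-dien-1-one
Conditions: AcCl (1.05 equiv), 2,4,6-collidine, CH2Cl2, −78 °C
Reagents that add atoms: acetyl chloride, CC(Cl)=O
Why: Selective acylation: the primary allylic hydroxyl is acetylated far faster than the hindered secondary one at −78 °C.

Step 13
Reactants: 24 2-[(4R)-2,2-dimethyl-1,3-dioxolan-4-yl]ethan-1-ol
Product: 25 [(4R)-2,2-dimethyl-1,3-dioxolan-4-yl]acetaldehyde
Conditions: Dess–Martin periodinane, CH2Cl2, 0 → 25 °C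
Reagents that add atoms: none
Why: Dess–Martin oxidation of the primary alcohol without eliminating the β-alkoxy aldehyde.

Step 14
Reactants: 25 [(4R)-2,2-dimethyl-1,3-dioxolan-4-yl]acetaldehyde
Product: 27 2-[(4R)-2,2-dimethyl-1,3-dioxolan-4-yl]prop-2-enal, via Mannich base 26 (not isolated)
Conditions: CH2=NMe2+ I−, Et3N, CH2Cl2, 25 °C
Reagents that add atoms: N,N-dimethylmethaniminium iodide, C=[N+](C)C.[I-]
Why: Mannich reaction with the iminium salt followed by loss of dimethylamine (Eschenmoser methylenation) gives the α-methylene aldehyde without touching the dioxolane stereocentre.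

Step 15
Reactants: 23 (2E,6E,9S,10R)-3-(acetoxymethyl)-10-ethynyl-9-hydroxy-7-methylcyclodeca-2,6-dien-1-one; 27 2-[(4R)-2,2-dimethyl-1,3-dioxolan-4-yl]prop-2-enal
Product: 28 (1S,3E,7E,9S,10S)-7-(acetoxymethyl)-10-ethynyl-9-hydroxy-3-methylcyclodeca-3,7-dien-1-yl 2-[(4R)-2,2-dimethyl-1,3-dioxolan-4-yl]prop-2-enoate
Conditions: SmI2 (30 mol %), 27 (5 equiv), THF, −10 °C
Reagents that add atoms: none
Why: Evans–Tishchenko reaction: hydride transfer within the samarium-bound hemiacetal of the C8 hydroxyl through a chair transition state reduces the C6 ketone 1,3-anti (6S, O6 trans to O8) and leaves the acyl group on O8, so one step sets C6, installs the side-chain ester and differentiates O6 from O8.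

Step 16
Reactants: 28 (1S,3E,7E,9S,10S)-7-(acetoxymethyl)-10-ethynyl-9-hydroxy-3-methylcyclodeca-3,7-dien-1-yl 2-[(4R)-2,2-dimethyl-1,3-dioxolan-4-yl]prop-2-enoate
Product: 29 (6S,7R,8S)-15-acetoxy-8-{2-[(4R)-2,2-dimethyl-1,3-dioxolan-4-yl]prop-2-enoyloxy}germacra-1(10)E,4,11(13)-trien-12,6-olide (C3 and C6 cis on C4=C5; cis-fused lactone)
Conditions: PdCl2 (10 mol %), PPh3 (20 mol %), SnCl2 (10 mol %), CO (7 atm), MeCN, 65 °C
Reagents that add atoms: carbon monoxide, [C-]#[O+]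
Why: Palladium-catalysed cyclocarbonylation of a homopropargylic alcohol (alkoxycarbonyl-palladium syn-addition to the alkyne, then protonolysis) gives the α-methylene γ-lactone, cis-fused because O6 and the ethynyl group are cis; O8 is already acylated and cannot compete.

Step 17
Reactants: 29 (6S,7R,8S)-15-acetoxy-8-{2-[(4R)-2,2-dimethyl-1,3-dioxolan-4-yl]prop-2-enoyloxy}germacra-1(10)E,4,11(13)-trien-12,6-olide
Product: 30 (6S,7R,8S)-15-acetoxy-8-{[(3R)-3,4-dihydroxy-2-methylidenebutanoyl]oxy}germacra-1(10)E,4,11(13)-trien-12,6-olide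
Conditions: AcOH/H2O (4:1), 30 °C
Reagents that add atoms: none
Why: Mild acid hydrolysis of the terminal acetonide; the allylic acetate, the lactone and the diene survive dilute acetic acid at 30 °C.

Step 18
Reactants: 30 (6S,7R,8S)-15-acetoxy-8-{[(3R)-3,4-dihydroxy-2-methylidenebutanoyl]oxy}germacra-1(10)E,4,11(13)-trien-12,6-olide
Product: 31 (1R,6S,7R,8S)-15-acetoxy-1-hydroperoxy-8-{[(3R)-3,4-dihydroxy-2-methylidenebutanoyl]oxy}germacra-4,10(14),11(13)-trien-12,6-olide (CNP0307408.1)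
Conditions: O2, tetraphenylporphyrin (cat.), visible light, CH2Cl2, −20 °C
Reagents that add atoms: oxygen, O=O
Why: Schenck ene reaction: singlet oxygen attacks the strained electron-rich E-1(10) olefin (the other alkenes are electron-poor or deactivated by allylic oxygen) from its outer face with abstraction of a C14 hydrogen, giving the 1-hydroperoxide and the 10(14)-methylene, the C14-β conformer leading to the 1β (1R) hydroperoxide as in the photooxygenation of 1(10)E-germacranolides.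

**Compound list**
1 | 2-(2-bromoethyl)-1,3-dioxolane | BrCCC1OCCO1 | starting material
2 | tert-butyl(diphenyl)(prop-2-yn-1-yloxy)silane | C#CCO[Si](c1ccccc1)(c1ccccc1)C(C)(C)C | starting material
3 | [2-(1,3-dioxolan-2-yl)ethyl]magnesium bromide | Br[Mg]CCC1OCCO1 | intermediate
4 | [2-(1,3-dioxolan-2-yl)ethyl]copper | [Cu]CCC1OCCO1 | intermediate
5 | [(1E)-2-(TBDPSO-methyl)-4-(1,3-dioxolan-2-yl)but-1-en-1-yl]copper (Cu cis to the dioxolanylethyl chain) | [Cu]/C=C(\CCC1OCCO1)CO[Si](c2ccccc2)(c3ccccc3)C(C)(C)C | intermediate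
6 | 2-[(3E)-3-{[tert-butyl(diphenyl)silyl]oxymethyl}-4-iodobut-3-en-1-yl]-1,3-dioxolane | I/C=C(\CCC1OCCO1)CO[Si](c2ccccc2)(c3ccccc3)C(C)(C)C | intermediate
7 | (4E)-4-{[tert-butyl(diphenyl)silyl]oxymethyl}-5-iodopent-4-enal | O=CCC/C(CO[Si](c1ccccc1)(c2ccccc2)C(C)(C)C)=C\I | intermediate
8 | furan-2-carbaldehyde (furfural) | O=Cc1ccco1 | starting material
9 | ethynyltri(propan-2-yl)silane | C#C[Si](C(C)C)(C(C)C)C(C)C | starting material
10 | lithium (triisopropylsilyl)acetylide | [Li]C#C[Si](C(C)C)(C(C)C)C(C)C | intermediate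
11 | rac-1-(furan-2-yl)-3-[tri(propan-2-yl)silyl]prop-2-yn-1-ol | OC(C#C[Si](C(C)C)(C(C)C)C(C)C)c1ccco1 | intermediate
12 | rac-(4S,5R)-4-hydroxy-5-{[tri(propan-2-yl)silyl]ethynyl}cyclopent-2-en-1-one (trans, racemate) | O=C1C=C[C@H](O)[C@H]1C#C[Si](C(C)C)(C(C)C)C(C)C.O=C1C=C[C@@H](O)[C@@H]1C#C[Si](C(C)C)(C(C)C)C(C)C | intermediate
13 | (4S,5R)-4-hydroxy-5-{[tri(propan-2-yl)silyl]ethynyl}cyclopent-2-en-1-one | O=C1C=C[C@H](O)[C@H]1C#C[Si](C(C)C)(C(C)C)C(C)C | intermediate
14 | (4S,5R)-4-{[tert-butyl(dimethyl)silyl]oxy}-5-{[tri(propan-2-yl)silyl]ethynyl}cyclopent-2-en-1-one | O=C1C=C[C@H](O[Si](C)(C)C(C)(C)C)[C@H]1C#C[Si](C(C)C)(C(C)C)C(C)C | intermediate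
15 | (4S,5R)-2-[(1R,4E)-4-(TBDPSO-methyl)-1-hydroxy-5-iodopent-4-en-1-yl]-4-(TBSO)-5-(TIPS-ethynyl)cyclopent-2-en-1-one | O=C1[C@H](C#C[Si](C(C)C)(C(C)C)C(C)C)[C@@H](O[Si](C)(C)C(C)(C)C)C=C1[C@H](O)CC/C(CO[Si](c2ccccc2)(c3ccccc3)C(C)(C)C)=C\I | intermediate
16 | dilithium enolate alkoxide formed from 15 by 1,4-hydride addition (C6 enolate, C1 alkoxide) | [Li]OC1=C([C@H](O[Li])CC/C(CO[Si](c2ccccc2)(c3ccccc3)C(C)(C)C)=C\I)C[C@H](O[Si](C)(C)C(C)(C)C)[C@H]1C#C[Si](C(C)C)(C(C)C)C(C)C | intermediate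
17 | (2S,4S,5R)-2-[(1R,4E)-4-(TBDPSO-methyl)-1-hydroxy-5-iodopent-4-en-1-yl]-4-(TBSO)-2-methyl-5-(TIPS-ethynyl)cyclopentan-1-one | O=C1[C@H](C#C[Si](C(C)C)(C(C)C)C(C)C)[C@@H](O[Si](C)(C)C(C)(C)C)C[C@@]1(C)[C@H](O)CC/C(CO[Si](c2ccccc2)(c3ccccc3)C(C)(C)C)=C\I | intermediate
18 | 4-methylbenzenesulfonate of 17 at the side-chain (1R)-hydroxyl | O=C1[C@H](C#C[Si](C(C)C)(C(C)C)C(C)C)[C@@H](O[Si](C)(C)C(C)(C)C)C[C@@]1(C)[C@H](OS(=O)(=O)c2ccc(C)cc2)CC/C(CO[Si](c3ccccc3)(c4ccccc4)C(C)(C)C)=C\I | intermediate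
19 | alkenyllithium from 18 (Li in place of I, geometry retained) | O=C1[C@H](C#C[Si](C(C)C)(C(C)C)C(C)C)[C@@H](O[Si](C)(C)C(C)(C)C)C[C@@]1(C)[C@H](OS(=O)(=O)c2ccc(C)cc2)CC/C(CO[Si](c3ccccc3)(c4ccccc4)C(C)(C)C)=C\[Li] | intermediate
20 | cis-fused cyclopenta-cycloheptene lithium alkoxide (new C5–C6 bond; O, CH3 and OTs cis) | [Li]O[C@@]12C=C(CO[Si](c3ccccc3)(c4ccccc4)C(C)(C)C)CC[C@@H](OS(=O)(=O)c5ccc(C)cc5)[C@]1(C)C[C@H](O[Si](C)(C)C(C)(C)C)[C@H]2C#C[Si](C(C)C)(C(C)C)C(C)C | intermediate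
21 | (2E,6E,9S,10R)-3-(TBDPSO-methyl)-9-(TBSO)-7-methyl-10-(TIPS-ethynyl)cyclodeca-2,6-dien-1-one (C6 ketone; 1(10)E; C3 and C6 cis on C4=C5) | O=C1/C=C(/CO[Si](c2ccccc2)(c3ccccc3)C(C)(C)C)CC/C=C(\C)C[C@H](O[Si](C)(C)C(C)(C)C)[C@H]1C#C[Si](C(C)C)(C(C)C)C(C)C | intermediate
22 | (2E,6E,9S,10R)-10-ethynyl-9-hydroxy-3-(hydroxymethyl)-7-methylcyclodeca-2,6-dien-1-one | O=C1/C=C(/CO)CC/C=C(\C)C[C@H](O)[C@H]1C#C | intermediate
23 | (2E,6E,9S,10R)-3-(acetoxymethyl)-10-ethynyl-9-hydroxy-7-methylcyclodeca-2,6-dien-1-one | O=C1/C=C(/COC(C)=O)CC/C=C(\C)C[C@H](O)[C@H]1C#C | intermediate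
24 | 2-[(4R)-2,2-dimethyl-1,3-dioxolan-4-yl]ethan-1-ol | OCC[C@@H]1COC(C)(C)O1 | starting material
25 | [(4R)-2,2-dimethyl-1,3-dioxolan-4-yl]acetaldehyde | O=CC[C@@H]1COC(C)(C)O1 | intermediate
26 | 3-(dimethylamino)-2-[(4R)-2,2-dimethyl-1,3-dioxolan-4-yl]propanal (both C2 epimers) | O=CC(CN(C)C)[C@@H]1COC(C)(C)O1 | intermediate
27 | 2-[(4R)-2,2-dimethyl-1,3-dioxolan-4-yl]prop-2-enal | O=CC(=C)[C@@H]1COC(C)(C)O1 | intermediate
28 | (1S,3E,7E,9S,10S)-7-(acetoxymethyl)-10-ethynyl-9-hydroxy-3-methylcyclodeca-3,7-dien-1-yl 2-[(4R)-2,2-dimethyl-1,3-dioxolan-4-yl]prop-2-enoate (6S-alcohol, 8-ester in target numbering) | O[C@H]1/C=C(/COC(C)=O)CC/C=C(\C)C[C@H](OC(=O)C(=C)[C@@H]2COC(C)(C)O2)[C@H]1C#C | intermediate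
29 | (6S,7R,8S)-15-acetoxy-8-{2-[(4R)-2,2-dimethyl-1,3-dioxolan-4-yl]prop-2-enoyloxy}germacra-1(10)E,4,11(13)-trien-12,6-olide | C=C1C(=O)O[C@H]2/C=C(/COC(C)=O)CC/C=C(\C)C[C@H](OC(=O)C(=C)[C@@H]3COC(C)(C)O3)[C@@H]12 | intermediate
30 | (6S,7R,8S)-15-acetoxy-8-{[(3R)-3,4-dihydroxy-2-methylidenebutanoyl]oxy}germacra-1(10)E,4,11(13)-trien-12,6-olide | C=C1C(=O)O[C@H]2/C=C(/COC(C)=O)CC/C=C(\C)C[C@H](OC(=O)C(=C)[C@@H](O)CO)[C@@H]12 | intermediate
31 | (1R,6S,7R,8S)-15-acetoxy-1-hydroperoxy-8-{[(3R)-3,4-dihydroxy-2-methylidenebutanoyl]oxy}germacra-4,10(14),11(13)-trien-12,6-olide | C=C1C(=O)O[C@H]2/C=C(/COC(C)=O)CC[C@@H](OO)C(=C)C[C@H](OC(=O)C(=C)[C@@H](O)CO)[C@@H]12 | target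

**Totals**
Total step count: 18. Longest linear sequence: 14 steps (steps 3–12, then 15–18, from furfural).

**Three steps most likely to fail**

Step 10 (the proposed new ring-expansion cascade). The alkenyllithium may be quenched by proton transfer before it closes the seven-membered ring, or the lithium alkoxide may not fragment cleanly. The fallback uses known chemistry only, sets out from 17 and comes back at 21. Hydrodeiodination of 17 (Pd(PPh3)4 cat., Bu3SnH, THF) gives the 1,1-disubstituted alkene, the des-iodo hydroxy ketone F1. Addition of CH2=CHMgBr/CeCl3 (THF, −78 °C) to the ketone gives the vinyl carbinol diol F2. Only the secondary hydroxyl is mesylated (MsCl, Et3N, CH2Cl2, −20 °C) to the monomesylate F3. Ring-closing metathesis with the second-generation Grubbs catalyst (H2IMes)(PCy3)Cl2Ru=CHPh (CH2Cl2, 40 °C) closes the cycloheptene to the bicyclic hydroxy mesylate F4. A classical Grob fragmentation (KOtBu, THF, 0 °C) then gives 21; either ring fusion fragments because the mesylate stays cis to the methyl group.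

Step 15 (Evans–Tishchenko reaction with an α-methylene aldehyde). The trivalent samarium alkoxide may add in a conjugate sense to the enal, or the enal may dimerise. The fallback sets out from 23 and 27 and comes back at 28. Pinnick oxidation of 27 (NaClO2, NaH2PO4, 2-methylbut-2-ene, t-BuOH/H2O) gives the acrylic acid F5. Yamaguchi esterification of 23 with it (2,4,6-trichlorobenzoyl chloride, Et3N, DMAP, toluene, 0 °C) gives the β-acyloxy ketone F6. Corey–Bakshi–Shibata reduction ((S)-2-methyl-CBS-oxazaborolidine, catecholborane, toluene, −78 °C, the alkenyl residue acting as the large group) then sets 6S by reagent control and gives 28.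

Step 16 (cyclocarbonylation next to an allylic acetate and an acid-sensitive diene). The Lewis-acidic divalent palladium/tin system may ionise the allylic esters or trigger transannular cyclisation. The fallback sets out from 28 and comes back at 29. Markovnikov hydrostannation (Mo(CO)3(CNtBu)3 cat., Bu3SnH, THF, 55 °C) gives the α-stannyl alkene F7. Iododestannylation (I2, CH2Cl2, −78 °C) gives the 2-iodoalkene F8. Base-mediated carbonylative lactonisation with zerovalent palladium (Pd(PPh3)4, CO 1 atm, Et3N, MeCN, 45 °C) then gives 29.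

**Further compounds**
F1 | step 10 | (2S,4S,5R)-2-[(1R)-4-(TBDPSO-methyl)-1-hydroxypent-4-en-1-yl]-4-(TBSO)-2-methyl-5-(TIPS-ethynyl)cyclopentan-1-one | O=C1[C@H](C#C[Si](C(C)C)(C(C)C)C(C)C)[C@@H](O[Si](C)(C)C(C)(C)C)C[C@@]1(C)[C@H](O)CCC(=C)CO[Si](c2ccccc2)(c3ccccc3)C(C)(C)C
F2 | step 10 | vinyl carbinol diol from F1 (vinyl on C6 trans to the C10 side chain) | O[C@@]1(C=C)[C@H](C#C[Si](C(C)C)(C(C)C)C(C)C)[C@@H](O[Si](C)(C)C(C)(C)C)C[C@@]1(C)[C@H](O)CCC(=C)CO[Si](c2ccccc2)(c3ccccc3)C(C)(C)C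
F3 | step 10 | secondary methanesulfonate of F2 | O[C@@]1(C=C)[C@H](C#C[Si](C(C)C)(C(C)C)C(C)C)[C@@H](O[Si](C)(C)C(C)(C)C)C[C@@]1(C)[C@H](OS(C)(=O)=O)CCC(=C)CO[Si](c2ccccc2)(c3ccccc3)C(C)(C)C
F4 | step 10 | cyclopentane-fused cycloheptenol methanesulfonate (tertiary C6–OH, C1–OMs cis to CH3) | O[C@]12C=C(CO[Si](c3ccccc3)(c4ccccc4)C(C)(C)C)CC[C@@H](OS(C)(=O)=O)[C@]1(C)C[C@H](O[Si](C)(C)C(C)(C)C)[C@H]2C#C[Si](C(C)C)(C(C)C)C(C)C
F5 | step 15 | 2-[(4R)-2,2-dimethyl-1,3-dioxolan-4-yl]prop-2-enoic acid | OC(=O)C(=C)[C@@H]1COC(C)(C)O1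
F6 | step 15 | (1S,3E,7E,10R)-7-(acetoxymethyl)-10-ethynyl-3-methyl-9-oxocyclodeca-3,7-dien-1-yl 2-[(4R)-2,2-dimethyl-1,3-dioxolan-4-yl]prop-2-enoate | O=C1/C=C(/COC(C)=O)CC/C=C(\C)C[C@H](OC(=O)C(=C)[C@@H]2COC(C)(C)O2)[C@H]1C#C
F7 | step 16 | 28 with the ethynyl group replaced by 1-(tributylstannyl)ethenyl | O[C@H]1/C=C(/COC(C)=O)CC/C=C(\C)C[C@H](OC(=O)C(=C)[C@@H]2COC(C)(C)O2)[C@H]1C(=C)[Sn](CCCC)(CCCC)CCCC
F8 | step 16 | 28 with the ethynyl group replaced by 1-iodoethenyl | O[C@H]1/C=C(/COC(C)=O)CC/C=C(\C)C[C@H](OC(=O)C(=C)[C@@H]2COC(C)(C)O2)[C@H]1C(I)=C
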